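## Retrosynthetic overview

1. Megaphone ⇐ a porosin-type hexahydrobenzofuranone: C=O reduction and hydrolytic 1,3-carbonyl transposition open a temporary dihydrofuran and release the C7–OH and the enone.
2. Porosin-type ketone ⇐ burchellin-type dienone by conjugate reduction of the α-methoxy enone (C5′ set under thermodynamic control).
3. Burchellin-type dienone ⇐ 2-allyl-4,5-dimethoxyphenol + (Z)-isoelemicin: oxidative dearomatisation, then a catalytic asymmetric cationic [3+2] coupling (C8–C1′, then C7–O) that mirrors the presumed biogenesis and sets C7, C8 and C1′ at once.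
4. Phenol ⇐ 3,4-dimethoxyphenol + allyl bromide (Claisen); alkene ⇐ 5-bromo-1,2,3-trimethoxybenzene + (Z)-propenylboronic acid.
5. Ring order: the six-membered ring is bought as an arene and dearomatised; the dihydrofuran ring is made in the key step and opened again in the last step.

The chiral acid is used as whichever antipode gives the (3aS) series; the first run shows which one that is.

Numbering note: neolignan numbering (C7, C8, C1′–C6′) is used next to benzofuran numbering.

## Route

Step 1
Reactants: 1 3,4-dimethoxyphenol; 2 allyl bromide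
Product: 3 4-(allyloxy)-1,2-dimethoxybenzene
Conditions: K2CO3, acetone, reflux
Reagents that add atoms: none
Why: Williamson ether synthesis; the phenoxide is O-allylated cleanly by the primary allylic bromide and no stereocentre is formed.

Step 2
Reactants: 3 4-(allyloxy)-1,2-dimethoxybenzene
Product: 5 2-allyl-4,5-dimethoxyphenol, via Claisen dienone 4 (not isolated)
Conditions: N,N-diethylaniline, 190 °C
Reagents that add atoms: none
Why: Aromatic Claisen rearrangement; the [3,3] shift goes to the unhindered ortho carbon rather than the one flanked by two oxygens, and the dienone tautomerises to the phenol, leaving no stereocentre.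

Step 3
Reactants: 6 5-bromo-1,2,3-trimethoxybenzene; 7 (Z)-prop-1-en-1-ylboronic acid
Product: 8 (Z)-isoelemicin
Conditions: Pd(PPh3)4 (3 mol %), K2CO3, DME/H2O, 80 °C
Reagents that add atoms: none
Why: Suzuki–Miyaura coupling; oxidative addition, transmetalation and reductive elimination retain the alkene geometry, so the Z double bond of 7 is carried into 8 and no stereocentre is formed.

Step 4
Reactants: 5 2-allyl-4,5-dimethoxyphenol; 8 (Z)-isoelemicin
Product: 11 (2R,3S,3aS)-3a-allyl-5-methoxy-3-methyl-2-(3,4,5-trimethoxyphenyl)-3,3a-dihydro-1-benzofuran-6(2H)-one, via quinone monoketal 9 (not isolated), via dimethyl ketal 10 (not isolated)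
Conditions: PhI(OAc)2, MeOH, 0 °C; evaporate (toluene azeotrope); then 8 (1.5 equiv), IDPi (BINOL-derived N-triflyl imidodiphosphorimidate acid, 3 mol %, antipode chosen to give 11), CH2Cl2, −78 to −40 °C; then 5 % aq. citric acid, THF, 0 °C
Reagents that add atoms: methanol, CO; water, O
Why: Proposed new method: PhI(OAc)2/MeOH turns the p-methoxyphenol into quinone monoketal 9 (routine oxidative dearomatisation), the confined chiral acid ionises 9 to a 4-methoxyphenoxonium (oxocarbenium) ion held in a chiral ion pair, the 5-OMe deactivates C-6 so that the Z-alkene attacks the allyl-bearing C-2 in a compact endo arrangement (trimethoxyphenyl stacked over the cation) and the vinylogous-ester oxygen then closes on the benzylic cation, which translates the Z geometry into 2,3-cis with 3-Me trans to 3a-allyl (C7, C8 and C1′ of the target) while the counter-anion selects the ring face (3aS), returning methanol gives ketal 10 and frees the catalyst, and mild aqueous acid unveils 11; the closest known reactions are the racemic Brønsted-acid- or SnCl4-promoted quinone-monoketal/propenylbenzene cationic [5+2] and [3+2] cycloadditions and chiral-counteranion-controlled additions to oxocarbenium ions.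

Step 5
Reactants: 11 (2R,3S,3aS)-3a-allyl-5-methoxy-3-methyl-2-(3,4,5-trimethoxyphenyl)-3,3a-dihydro-1-benzofuran-6(2H)-one
Product: 13 (2R,3S,3aR,5R)-3a-allyl-5-methoxy-3-methyl-2-(3,4,5-trimethoxyphenyl)-3,3a,4,5-tetrahydro-1-benzofuran-6(2H)-one, via 5-epimer 12 (not isolated)
Conditions: Cu(OAc)2·H2O (5 mol %), 1,2-bis(diphenylphosphino)benzene (5 mol %), (EtO)2MeSiH (1.5 equiv), t-BuOH (2 equiv), toluene, 0 °C to rt; then K2CO3, MeOH, rt
Reagents that add atoms: none
Why: Copper hydride conjugate reduction (Stryker type); the soft Cu–H adds to the only accessible β-carbon (C-4) of the α-methoxy enone and leaves the allyl group, the β-alkoxy enone and the carbonyl alone, protonation from the face away from the pseudo-axial allyl first gives mainly 5-epimer 12, and K2CO3/MeOH equilibrates the α-methoxy ketone to 13, whose 5-OMe is pseudo-equatorial and trans to the 3a-allyl (5R, the C5′ centre of the target).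

Step 6
Reactants: 13 (2R,3S,3aR,5R)-3a-allyl-5-methoxy-3-methyl-2-(3,4,5-trimethoxyphenyl)-3,3a,4,5-tetrahydro-1-benzofuran-6(2H)-one
Product: 15 megaphone, via allylic alcohol 14 (not isolated)
Conditions: i-Bu2AlH, CH2Cl2, −78 °C; then 1 M HCl, THF, 0 °C
Reagents that add atoms: water, O
Why: Stork–Danheiser 1,3-carbonyl transposition; i-Bu2AlH adds 1,2 to the vinylogous-ester carbonyl, dilute acid ionises the allylic alcohol to the ring-oxygen-stabilised allyl cation, water adds at C-7a and the hemiketal collapses to the enone with release of the C7 hydroxyl, the C7–O bond never being broken so that C7, C8, C1′ and C5′ keep their configuration and the transient C-6 carbinol centre of 14 is destroyed.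

## Compound list

1 | 3,4-dimethoxyphenol | COc1ccc(O)cc1OC | starting material
2 | allyl bromide (3-bromoprop-1-ene) | C=CCBr | starting material
3 | 4-(allyloxy)-1,2-dimethoxybenzene | C=CCOc1ccc(OC)c(OC)c1 | intermediate
4 | 6-allyl-3,4-dimethoxycyclohexa-2,4-dien-1-one (racemic Claisen dienone, not isolated) | C=CCC1C=C(OC)C(OC)=CC1=O | intermediate
5 | 2-allyl-4,5-dimethoxyphenol | C=CCc1cc(OC)c(OC)cc1O | intermediate
6 | 5-bromo-1,2,3-trimethoxybenzene | COc1cc(Br)cc(OC)c1OC | starting material
7 | (Z)-prop-1-en-1-ylboronic acid | C/C=C\B(O)O | starting material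
8 | (Z)-isoelemicin, 1,2,3-trimethoxy-5-[(Z)-prop-1-en-1-yl]benzene | C/C=C\c1cc(OC)c(OC)c(OC)c1 | intermediate
9 | 2-allyl-4,4,5-trimethoxycyclohexa-2,5-dien-1-one (quinone monoketal, not isolated) | C=CCC1=CC(OC)(OC)C(OC)=CC1=O | intermediate
10 | (2R,3S,3aS)-3a-allyl-5,6,6-trimethoxy-3-methyl-2-(3,4,5-trimethoxyphenyl)-2,3,3a,6-tetrahydro-1-benzofuran (dimethyl ketal of 11, not isolated) | O1[C@@H](c3cc(OC)c(OC)c(OC)c3)[C@@H](C)[C@@]2(CC=C)C=C(OC)C(OC)(OC)C=C12 | intermediate
11 | (2R,3S,3aS)-3a-allyl-5-methoxy-3-methyl-2-(3,4,5-trimethoxyphenyl)-3,3a-dihydro-1-benzofuran-6(2H)-one (burchellin type; 2-aryl and 3-methyl cis, 3-methyl trans to 3a-allyl) | O1[C@@H](c3cc(OC)c(OC)c(OC)c3)[C@@H](C)[C@@]2(CC=C)C=C(OC)C(=O)C=C12 | intermediate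
12 | (2R,3S,3aR,5S)-3a-allyl-5-methoxy-3-methyl-2-(3,4,5-trimethoxyphenyl)-3,3a,4,5-tetrahydro-1-benzofuran-6(2H)-one (5-epimer, OMe cis to allyl, not isolated) | O1[C@@H](c3cc(OC)c(OC)c(OC)c3)[C@@H](C)[C@@]2(CC=C)C[C@H](OC)C(=O)C=C12 | intermediate
13 | (2R,3S,3aR,5R)-3a-allyl-5-methoxy-3-methyl-2-(3,4,5-trimethoxyphenyl)-3,3a,4,5-tetrahydro-1-benzofuran-6(2H)-one (porosin type; 5-OMe trans to 3a-allyl) | O1[C@@H](c3cc(OC)c(OC)c(OC)c3)[C@@H](C)[C@@]2(CC=C)C[C@@H](OC)C(=O)C=C12 | intermediate
14 | (2R,3S,3aR,5R,6R)-3a-allyl-5-methoxy-3-methyl-2-(3,4,5-trimethoxyphenyl)-2,3,3a,4,5,6-hexahydro-1-benzofuran-6-ol (major C-6 epimer drawn, both converge; not isolated) | O1[C@@H](c3cc(OC)c(OC)c(OC)c3)[C@@H](C)[C@@]2(CC=C)C[C@@H](OC)[C@H](O)C=C12 | intermediate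
15 | megaphone, (4R,6R)-6-allyl-6-[(1R,2S)-1-hydroxy-1-(3,4,5-trimethoxyphenyl)propan-2-yl]-4-methoxycyclohex-2-en-1-one | C=CC[C@]1([C@H](C)[C@@H](O)c2cc(OC)c(OC)c(OC)c2)C[C@@H](OC)C=CC1=O | target

## Count and risks

Total step count: 6. Longest linear sequence: 5 steps (steps 1, 2, 4, 5 and 6 from 3,4-dimethoxyphenol); step 3 is the convergent branch.

**Most likely to fail, first: step 4.** The chiral-anion control of this cationic cycloaddition has no direct precedent. The strong acid may isomerise or oligomerise 8, the [5+2] bicyclic adduct may compete, and C-2 of 11 may epimerise through the benzylic cation.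

The fallback sets out from 5 and comes back at 11. It replaces the Brønsted-acid ion pair by a chiral Lewis acid on a quinone, a cycloaddition class with known asymmetric variants.

- 5 is oxidised with (NH4)2Ce(NO3)6 in MeCN/H2O at 0 °C to 2-allyl-5-methoxy-1,4-benzoquinone F1.
- F1 and 8 are combined with a stoichiometric chiral tetravalent-titanium TADDOLate (TiCl4/Ti(OiPr)4/TADDOL, CH2Cl2, −78 to 0 °C). Chelation between the C-4 carbonyl and the 5-OMe directs the alkene to the allyl-bearing carbon. The zwitterion closes through C-6 and loses the O-methyl group, giving (1S,5S,6R,7S)-5-allyl-3-hydroxy-6-methyl-7-(3,4,5-trimethoxyphenyl)bicyclo[3.2.1]oct-3-ene-2,8-dione F2 (methyl and aryl both endo).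
- O-methylation (Me2SO4, K2CO3, acetone) gives the methyl ether, (1S,5S,6R,7S)-5-allyl-3-methoxy-6-methyl-7-(3,4,5-trimethoxyphenyl)bicyclo[3.2.1]oct-3-ene-2,8-dione F3.
- Brief TsOH treatment (CH2Cl2, rt) moves the benzylic carbon from C-1 to the oxygen of the C-8 carbonyl through the benzylic cation and gives 11.

**Second: step 5.** The β-carbon is next to a quaternary centre and the carbonyl is deactivated as a vinylogous ester, so the reduction may stall or go 1,2. The C-5 configuration depends on the equilibration.

The fallback sets out from 5 and 8 and comes back at 13. It does the conjugate reduction before the dihydrofuran exists.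

- Step 4 is quenched cold (−78 °C, aqueous work-up) to intercept the kinetic [5+2] adduct, the bicyclic enone F3. Its C-2 carbonyl is an ordinary α-methoxy enone, not a vinylogous ester. F3 can also be taken from F1 and F2 above.
- The same copper hydride conditions reduce the enone to (1S,3R,5R,6R,7S)-5-allyl-3-methoxy-6-methyl-7-(3,4,5-trimethoxyphenyl)bicyclo[3.2.1]octane-2,8-dione F4.
- TsOH (CH2Cl2, rt) triggers the 1,3-shift of the benzylic carbon onto the oxygen of the bridging carbonyl and gives 13 directly. C-5 is equilibrated with K2CO3/MeOH as before.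

**Third: step 6.** The acid needed for the hydrolysis can also ionise the trimethoxybenzylic C7–O bond, leading to C7 epimerisation or elimination to the styrene, or it can eliminate methanol from the γ-methoxy enone. Water capture of that benzylic cation anti to the quaternary carbon (Felkin sense) would give the same C7 configuration as the retentive pathway, which limits the damage but does not remove the risk.

The fallback sets out from 14 and comes back at 15. It avoids an acidic medium altogether.

- 14 is isolated after a Rochelle-salt work-up of the i-Bu2AlH reduction.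
- Its C-6 hydroxyl is activated with Ms2O and i-Pr2NEt (CH2Cl2, −40 °C) as (2R,3S,3aR,5R,6R)-3a-allyl-5-methoxy-3-methyl-2-(3,4,5-trimethoxyphenyl)-2,3,3a,4,5,6-hexahydro-1-benzofuran-6-yl methanesulfonate F5.
- F5 ionises on its own to the ring-oxygen-stabilised allyl cation. Aqueous NaHCO3/THF adds water at C-7a and the hemiketal opens to 15.

## Further compounds

F1 | step 4 | 2-allyl-5-methoxy-1,4-benzoquinone | C=CCC1=CC(=O)C(OC)=CC1=O
F2 | step 4 | (1S,5S,6R,7S)-5-allyl-3-hydroxy-6-methyl-7-(3,4,5-trimethoxyphenyl)bicyclo[3.2.1]oct-3-ene-2,8-dione (6-methyl and 7-aryl endo) | C=CC[C@]12C=C(O)C(=O)[C@H](C1=O)[C@@H](c3cc(OC)c(OC)c(OC)c3)[C@H]2C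
F3 | step 4 | (1S,5S,6R,7S)-5-allyl-3-methoxy-6-methyl-7-(3,4,5-trimethoxyphenyl)bicyclo[3.2.1]oct-3-ene-2,8-dione (6-methyl and 7-aryl endo) | C=CC[C@]12C=C(OC)C(=O)[C@H](C1=O)[C@@H](c3cc(OC)c(OC)c(OC)c3)[C@H]2C
F4 | step 5 | (1S,3R,5R,6R,7S)-5-allyl-3-methoxy-6-methyl-7-(3,4,5-trimethoxyphenyl)bicyclo[3.2.1]octane-2,8-dione (C-3 drawn as the epimer that maps onto C-5 of 13) | C=CC[C@]12C[C@@H](OC)C(=O)[C@H](C1=O)[C@@H](c3cc(OC)c(OC)c(OC)c3)[C@H]2C
F5 | step 6 | (2R,3S,3aR,5R,6R)-3a-allyl-5-methoxy-3-methyl-2-(3,4,5-trimethoxyphenyl)-2,3,3a,4,5,6-hexahydro-1-benzofuran-6-yl methanesulfonate | O1[C@@H](c3cc(OC)c(OC)c(OC)c3)[C@@H](C)[C@@]2(CC=C)C[C@@H](OC)[C@H](OS(C)(=O)=O)C=C12
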